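**Retrosynthetic overview**
1. Artoflavanone ⇒ its isomeric 5-O-(2-methylbut-3-en-2-yl) ether by aromatic Claisen rearrangement: the group that masks the C5 oxygen becomes the C6 prenyl group and the 5-OH is revealed.
2. That flavanone ether ⇒ enol silane of a 2-fluoro-6-alkoxy-4-methoxyacetophenone + 3,4,5-trimethoxybenzaldehyde in one flask: C3–C2 by catalytic asymmetric Mukaiyama aldol, O1–C8a by fluoride-relayed intramolecular SNAr (a formal [4+2] of the C3–C4–C4a–C8a unit with the aldehyde C2=O1).
3. Enabling feature: ring C is a β-aryloxy ketone, O1–C2–C3–C4(=O)–C4a=C8a. C8a of ring A is ortho to the C4 carbonyl and meta to both ring-A oxygens (C5, C7), so a fluorine on C8a is displaced by the C2 oxygen; C3 is the enolisable methyl carbon of the C4 acetyl group.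
4. Fluoro ketone ⇒ 2,6-difluoro-4-methoxyacetophenone (one fluorine exchanged for the tertiary allyl oxide, the other kept as leaving group for the key step) ⇒ 3,5-difluoroanisole + N-methoxy-N-methylacetamide.
5. Ring order: rings A and B are bought as benzenes; ring C is the only ring made, in the key step, together with the C2 stereocentre.

Key step: step 4

Assumption: the D-tryptophan-derived (R) antipode of the oxazaborolidinone is taken to steer the enol silane to the Si face of the aldehyde; the sense is to be confirmed on the parent acetophenone enol silane/benzaldehyde pair, and the (S) antipode used if it proves opposite.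

**Step 1**
Reactants: 1 3,5-difluoroanisole; 2 N-methoxy-N-methylacetamide
Product: 5 1-(2,6-difluoro-4-methoxyphenyl)ethan-1-one, via aryllithium 3 (not isolated), via lithium hemiaminal 4 (not isolated)
Conditions: n-BuLi, THF, −78 °C; then 2, −78 → −20 °C; then H2O
Reagents that add atoms: none
Why: Deprotonation of 1 at the position flanked by both fluorines (directed ortho-metalation at the most acidic ring C–H) gives aryllithium 3, which at −78 °C adds once to the N-methoxy-N-methylamide to form the chelated adduct 4 (Weinreb ketone synthesis) that collapses to ketone 5 only on aqueous work-up; no stereocentre is formed.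

**Step 2**
Reactants: 5 1-(2,6-difluoro-4-methoxyphenyl)ethan-1-one; 6 2-methylbut-3-en-2-ol
Product: 8 1-[2-fluoro-4-methoxy-6-(2-methylbut-3-en-2-yloxy)phenyl]ethan-1-one, via sodium alkoxide 7 (not isolated)
Conditions: NaH, 6 (excess), THF, 0 °C; then 5, 0 → 45 °C
Reagents that add atoms: none
Why: Nucleophilic aromatic substitution (SNAr) of one of the two equivalent fluorines ortho to the acetyl group by tertiary alkoxide 7 is regiochemically unambiguous, and the bulky new ortho ether twists the carbonyl out of conjugation so that the second fluorine should survive; no stereocentre is formed.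

**Step 3**
Reactants: 8 1-[2-fluoro-4-methoxy-6-(2-methylbut-3-en-2-yloxy)phenyl]ethan-1-one
Product: 10 {1-[2-fluoro-4-methoxy-6-(2-methylbut-3-en-2-yloxy)phenyl]ethenyloxy}trimethylsilane, via lithium enolate 9 (not isolated)
Conditions: LiN(SiMe3)2, THF, −78 °C; then Me3SiCl, −78 → 0 °C; pentane, filtration, no aqueous work-up
Reagents that add atoms: chlorotrimethylsilane, C[Si](C)(C)Cl
Why: Kinetic deprotonation of the only enolisable position (the acetyl CH3) and O-silylation of lithium enolate 9 (enol silane formation) should leave the base-stable tertiary allyl ether and the aryl fluoride untouched at low temperature; no stereocentre is formed.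

**Step 4**
Reactants: 10 {1-[2-fluoro-4-methoxy-6-(2-methylbut-3-en-2-yloxy)phenyl]ethenyloxy}trimethylsilane; 11 3,4,5-trimethoxybenzaldehyde
Product: 13 (2S)-7-methoxy-5-(2-methylbut-3-en-2-yloxy)-2-(3,4,5-trimethoxyphenyl)-2,3-dihydro-4H-chromen-4-one, via silyl aldol 12 (not isolated)
Conditions: (R)-2-butyl-4-(1H-indol-3-ylmethyl)-3-(4-methylphenylsulfonyl)-1,3,2-oxazaborolidin-5-one (C22H25BN2O4S, 20 mol%), EtCN, −78 °C; then CsF (50 mol%), DMF, −20 °C → rt
Reagents that add atoms: none
Why: The boron Lewis acid binds aldehyde 11 and enol silane 10 adds to its Si face (catalytic asymmetric Mukaiyama aldol, new C3–C2 bond), silyl transfer to the aldolate oxygen releasing β-silyloxy ketone 12 and the catalyst; fluoride then strips the silyl group and the C2 oxygen attacks C8a in an intramolecular addition–elimination (SNAr, new O1–C8a bond), the expelled fluoride carrying the chain so that Me3SiF is the only by-product. The closest known reaction types are the oxazaborolidinone-catalysed Mukaiyama aldol of aryl methyl ketone enol silanes with aromatic aldehydes and the fluoride- or base-mediated cyclisation of 2-fluoroaryl ketones carrying a β-oxygen nucleophile to benzopyran-4-ones. Ring C closes as a six-membered ring, 6-endo-trig with respect to the C4a=C8a–C4=O unit, through an anionic σ-complex whose charge is taken up by the C4 carbonyl. The single new stereocentre, C2, is set in the aldol stage by the chiral catalyst, and because its C–O bond is not broken in the ring closure the (S) configuration should be carried into 13. The step needs ring closure to outrun retro-aldol cleavage and to expel fluoride rather than the C5 alkoxide: the fluorine at C8a is ortho to the carbonyl and meta to both ring-A oxygen substituents, fluoride is by far the better leaving group, and sub-stoichiometric CsF keeps the concentration of free alkoxide low.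

**Step 5**
Reactants: 13 (2S)-7-methoxy-5-(2-methylbut-3-en-2-yloxy)-2-(3,4,5-trimethoxyphenyl)-2,3-dihydro-4H-chromen-4-one
Product: 14 artoflavanone
Conditions: PhMe (degassed), 110 °C
Reagents that add atoms: none
Why: Aromatic Claisen rearrangement: the [3,3] shift of the aryl 1,1-dimethylallyl ether delivers the CH2 terminus to C6, the only ortho position that carries hydrogen, and enolisation restores ring A with the 5-OH hydrogen-bonded to C4=O, while the neutral, aprotic conditions should leave C2 untouched (no new stereocentre).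

**Compound list**
1 | 3,5-difluoroanisole (1,3-difluoro-5-methoxybenzene) | COc1cc(F)cc(F)c1 | starting material
2 | N-methoxy-N-methylacetamide | CC(=O)N(C)OC | starting material
3 | (2,6-difluoro-4-methoxyphenyl)lithium (formed in the flask) | [Li]c1c(F)cc(OC)cc1F | intermediate
4 | lithium 1-(2,6-difluoro-4-methoxyphenyl)-1-[methoxy(methyl)amino]ethan-1-olate (formed in the flask) | [Li+].[O-]C(C)(N(C)OC)c1c(F)cc(OC)cc1F | intermediate
5 | 1-(2,6-difluoro-4-methoxyphenyl)ethan-1-one | CC(=O)c1c(F)cc(OC)cc1F | intermediate
6 | 2-methylbut-3-en-2-ol | CC(C)(O)C=C | starting material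
7 | sodium 2-methylbut-3-en-2-olate (formed in the flask) | [Na+].[O-]C(C)(C)C=C | intermediate
8 | 1-[2-fluoro-4-methoxy-6-(2-methylbut-3-en-2-yloxy)phenyl]ethan-1-one | CC(=O)c1c(F)cc(OC)cc1OC(C)(C)C=C | intermediate
9 | lithium 1-[2-fluoro-4-methoxy-6-(2-methylbut-3-en-2-yloxy)phenyl]ethen-1-olate (formed in the flask) | [Li+].[O-]C(=C)c1c(F)cc(OC)cc1OC(C)(C)C=C | intermediate
10 | {1-[2-fluoro-4-methoxy-6-(2-methylbut-3-en-2-yloxy)phenyl]ethenyloxy}trimethylsilane | C=C(O[Si](C)(C)C)c1c(F)cc(OC)cc1OC(C)(C)C=C | intermediate
11 | 3,4,5-trimethoxybenzaldehyde | COc1cc(C=O)cc(OC)c1OC | starting material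
12 | (3S)-1-[2-fluoro-4-methoxy-6-(2-methylbut-3-en-2-yloxy)phenyl]-3-(3,4,5-trimethoxyphenyl)-3-(trimethylsilyloxy)propan-1-one (formed in the flask) | C=CC(C)(C)Oc1cc(OC)cc(F)c1C(=O)C[C@@H](c1cc(OC)c(OC)c(OC)c1)O[Si](C)(C)C | intermediate
13 | (2S)-7-methoxy-5-(2-methylbut-3-en-2-yloxy)-2-(3,4,5-trimethoxyphenyl)-2,3-dihydro-4H-chromen-4-one | C=CC(C)(C)Oc1cc(OC)cc2c1C(=O)C[C@@H](c1cc(OC)c(OC)c(OC)c1)O2 | intermediate
14 | artoflavanone, (2S)-5-hydroxy-7-methoxy-6-(3-methylbut-2-en-1-yl)-2-(3,4,5-trimethoxyphenyl)-2,3-dihydro-4H-chromen-4-one | COc1cc2c(c(O)c1CC=C(C)C)C(=O)C[C@@H](c1cc(OC)c(OC)c(OC)c1)O2 | target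

**Step count and risks**
Total steps: 5. Longest linear sequence: 5 steps (1 → 5 → 8 → 10 → 13 → 14).

Steps most likely to fail, in order of risk:

1) Step 4. The processes to fear are insufficient facial selectivity with this hindered enol silane and electron-rich aldehyde, and retro-aldol cleavage or β-elimination of the silyl aldol when fluoride is added to the same flask, which would erode the enantiomeric purity or stop at an enone. The fallback sets out from 8 and returns at 13, and fixes the stereocentre by conjugate borylation instead of aldol addition. Claisen–Schmidt condensation of 8 with 11 (NaOH, EtOH, 0 °C) should give the (E)-2'-fluorochalcone F1. Copper-catalysed enantioselective β-borylation should then give the (S)-β-boryl ketone F2; the conditions are CuCl, NaOt-Bu, B2pin2, MeOH, THF, with the enantiomer of 1-[2-(diphenylphosphino)ferrocenyl]ethyldicyclohexylphosphine that leads to the S product. Oxidation with NaBO3·4H2O (THF/H2O), which proceeds with retention, should give the (S)-β-hydroxy ketone F3. Ring closure of the isolated alcohol by SNAr (NaH, THF, 0 °C) then leads back to 13.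

2) Step 2. The process to fear is enolisation of the acetyl group by the hindered tertiary alkoxide, leading to sluggish substitution, self-condensation or a second substitution. The fallback sets out from 5 and returns at 8, and attaches the tertiary allyl group to a phenol instead. Hydroxide SNAr on 5 (KOH, DMSO/H2O, 60 °C) should give the phenol F4; the phenoxide formed shuts down a second substitution. O-Alkylation with 3-chloro-3-methylbut-1-yne (CuCl2·2H2O cat., DBU, MeCN) should give the 1,1-dimethylpropargyl ether F5. Semihydrogenation (H2, Pd/CaCO3 poisoned with Pb(OAc)2, quinoline, EtOAc) then leads back to 8.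

3) Step 5. The processes to fear are fragmentation of the tertiary allyl aryl ether (loss of isoprene), migration to C8 by a para pathway, and erosion of the C2 configuration on heating the flavanone. The fallback sets out from 8 and returns at 14, and moves the rearrangement in front of the ring closure. Heating 8 (PhMe, 110 °C) should give the ortho-prenyl phenol F6 by Claisen rearrangement on the robust ketone. Protection (MOMCl, NaH, DMF, 0 °C) should give the MOM ether F7, and LiN(SiMe3)2/Me3SiCl the enol silane F8. The conditions of step 4 with 11 should give, by way of the silyl aldol F9, the 5-O-MOM flavanone F10. Mild acid (HCl, MeOH, rt) then removes the MOM group and leads to 14.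

**Further compounds**
F1 | step 4 | (E)-1-[2-fluoro-4-methoxy-6-(2-methylbut-3-en-2-yloxy)phenyl]-3-(3,4,5-trimethoxyphenyl)prop-2-en-1-one | C=CC(C)(C)Oc1cc(OC)cc(F)c1C(=O)/C=C/c1cc(OC)c(OC)c(OC)c1
F2 | step 4 | (3S)-1-[2-fluoro-4-methoxy-6-(2-methylbut-3-en-2-yloxy)phenyl]-3-(4,4,5,5-tetramethyl-1,3,2-dioxaborolan-2-yl)-3-(3,4,5-trimethoxyphenyl)propan-1-one | C=CC(C)(C)Oc1cc(OC)cc(F)c1C(=O)C[C@@H](c1cc(OC)c(OC)c(OC)c1)B1OC(C)(C)C(C)(C)O1
F3 | step 4 | (3S)-1-[2-fluoro-4-methoxy-6-(2-methylbut-3-en-2-yloxy)phenyl]-3-hydroxy-3-(3,4,5-trimethoxyphenyl)propan-1-one | C=CC(C)(C)Oc1cc(OC)cc(F)c1C(=O)C[C@@H](c1cc(OC)c(OC)c(OC)c1)O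
F4 | step 2 | 1-(2-fluoro-6-hydroxy-4-methoxyphenyl)ethan-1-one | CC(=O)c1c(F)cc(OC)cc1O
F5 | step 2 | 1-[2-fluoro-4-methoxy-6-(2-methylbut-3-yn-2-yloxy)phenyl]ethan-1-one | CC(=O)c1c(F)cc(OC)cc1OC(C)(C)C#C
F6 | step 5 | 1-[6-fluoro-2-hydroxy-4-methoxy-3-(3-methylbut-2-en-1-yl)phenyl]ethan-1-one | CC(=O)c1c(F)cc(OC)c(CC=C(C)C)c1O
F7 | step 5 | 1-[6-fluoro-4-methoxy-2-(methoxymethoxy)-3-(3-methylbut-2-en-1-yl)phenyl]ethan-1-one | CC(=O)c1c(F)cc(OC)c(CC=C(C)C)c1OCOC
F8 | step 5 | {1-[6-fluoro-4-methoxy-2-(methoxymethoxy)-3-(3-methylbut-2-en-1-yl)phenyl]ethenyloxy}trimethylsilane | C=C(O[Si](C)(C)C)c1c(F)cc(OC)c(CC=C(C)C)c1OCOC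
F9 | step 5 | (3S)-1-[6-fluoro-4-methoxy-2-(methoxymethoxy)-3-(3-methylbut-2-en-1-yl)phenyl]-3-(3,4,5-trimethoxyphenyl)-3-(trimethylsilyloxy)propan-1-one | COCOc1c(CC=C(C)C)c(OC)cc(F)c1C(=O)C[C@@H](c1cc(OC)c(OC)c(OC)c1)O[Si](C)(C)C
F10 | step 5 | (2S)-7-methoxy-5-(methoxymethoxy)-6-(3-methylbut-2-en-1-yl)-2-(3,4,5-trimethoxyphenyl)-2,3-dihydro-4H-chromen-4-one | COCOc1c(CC=C(C)C)c(OC)cc2c1C(=O)C[C@@H](c1cc(OC)c(OC)c(OC)c1)O2
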